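**Plan**
- Retrosynthetic cuts, in order: the four O–Si bonds; C2–C3 of ring C (carbenoid C–H insertion); the diazo group on the carbon next to C4 (diazo transfer to an acetyl group); C8–CH2 of the side chain (Negishi coupling); O1–CH2 to ring B (Mitsunobu ether); Cα–CH2 inside the side chain (auxiliary-controlled alkylation).
- Enabling feature: C2 is a benzylic CH bonded to O1 and to the electron-rich ring B, and C3 is the α-carbon of the C4 ketone on C4a. A carbenoid at C3 can therefore insert into a benzylic C–H of a benzyl ether on the C8a oxygen and close ring C.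
- Forward order: ring A (an acetophenone) is silylated and iodinated, ring B is attached to the future O1 as a benzyl ether, the side chain is joined at C8, the acetyl group becomes a diazomethyl ketone, ring C closes last, and all silyl groups are then removed.
- Stereochemistry: the side-chain centre (R) comes from a deconjugative Evans alkylation with (4S)-4-benzyloxazolidin-2-one; C2 (S) comes from the chiral dirhodium catalyst of the insertion.

Key step: step 14

Abbreviations: TBS = tert-butyldimethylsilyl, TES = triethylsilyl; acetophenone ring positions carry primed numbers (C1' bears the acetyl group).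

Assumption: the sense of induction of Rh2(DOSP)4, dirhodium tetrakis[N-(4-dodecylphenylsulfonyl)prolinate], at C2 cannot be predicted with certainty for this substrate; the catalyst enantiomer that leads to the 2S series is assigned by a test run.

**Route**

Step 1
Reactants: 1 2',6'-dihydroxy-4'-methoxyacetophenone
Product: 2 1-{2-[(TBS)oxy]-6-hydroxy-4-methoxyphenyl}ethan-1-one
Conditions: TBSCl (1.05 equiv), imidazole, DMF, 0 °C
Reagents that add atoms: tert-butyldimethylsilyl chloride, `CC(C)(C)[Si](C)(C)Cl`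
Why: Phenol silylation (silyl ether formation); the two hydroxyls of 1 are equivalent, and after the first is silylated the second stays locked in a hydrogen bond to the acetyl carbonyl, so one equivalent of reagent should stop at the mono-ether.

Step 2
Reactants: 2 1-{2-[(TBS)oxy]-6-hydroxy-4-methoxyphenyl}ethan-1-one
Product: 3 1-{6-[(TBS)oxy]-2-hydroxy-3-iodo-4-methoxyphenyl}ethan-1-one
Conditions: NIS (1.05 equiv), CF3CO2H (10 mol %), MeCN, 0 °C
Reagents that add atoms: N-iodosuccinimide, `O=C1CCC(=O)N1I`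
Why: Electrophilic aromatic iodination; the free chelated phenol directs iodine to its ortho carbon C3', which is also the less crowded open position because C5' lies next to the bulky silyloxy group, in line with the known C3 iodination of 2-hydroxy-4,6-dialkoxyacetophenones.

Step 3
Reactants: 4 2,4-dihydroxybenzaldehyde
Product: 5 2,4-bis[(TBS)oxy]benzaldehyde
Conditions: TBSCl (2.4 equiv), imidazole, DMF, 25 °C
Reagents that add atoms: tert-butyldimethylsilyl chloride, `CC(C)(C)[Si](C)(C)Cl`
Why: Standard bis-silylation of a dihydroxybenzaldehyde (silyl ether formation) with excess reagent, the chelated 2-hydroxyl reacting more slowly but fully in DMF.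

Step 4
Reactants: 5 2,4-bis[(TBS)oxy]benzaldehyde
Product: 6 {2,4-bis[(TBS)oxy]phenyl}methanol
Conditions: NaBH4, THF/EtOH, 0 °C
Reagents that add atoms: none
Why: Borohydride reduction of an aryl aldehyde to the benzylic alcohol, kept cold and short so that the ortho silyl group does not move to the new alkoxide.

Step 5
Reactants: 3 1-{6-[(TBS)oxy]-2-hydroxy-3-iodo-4-methoxyphenyl}ethan-1-one, 6 {2,4-bis[(TBS)oxy]phenyl}methanol
Product: 7 1-[2-({2,4-bis[(TBS)oxy]phenyl}methoxy)-6-[(TBS)oxy]-3-iodo-4-methoxyphenyl]ethan-1-one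
Conditions: PPh3, DIAD, THF, 0 → 25 °C
Reagents that add atoms: none
Why: Mitsunobu etherification; the acidic phenol of 3 (flanked by acyl and iodine) is a competent pronucleophile and the primary, electron-rich benzylic oxyphosphonium is displaced readily, which avoids the unstable 2,4-bis(silyloxy)benzyl halide.

Step 6
Reactants: 8 (4S)-4-benzyl-1,3-oxazolidin-2-one, 9 3-methylbut-2-enoyl chloride
Product: 11 (4S)-4-benzyl-3-(3-methylbut-2-enoyl)-1,3-oxazolidin-2-one, via N-lithio oxazolidinone 10 (not isolated)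
Conditions: n-BuLi, THF, −78 °C; then 9, −78 → 0 °C
Reagents that add atoms: none
Why: N-Acylation of the lithiated Evans oxazolidinone with an acid chloride at low temperature, a standard imide formation.

Step 7
Reactants: 11 (4S)-4-benzyl-3-(3-methylbut-2-enoyl)-1,3-oxazolidin-2-one, 12 prenyl bromide (1-bromo-3-methylbut-2-ene)
Product: 14 (4S)-4-benzyl-3-[(2S)-5-methyl-2-(prop-1-en-2-yl)hex-4-enoyl]-1,3-oxazolidin-2-one, via sodium dienolate 13 (not isolated)
Conditions: NaN(SiMe3)2 (1.05 equiv), THF, −78 °C; then 12, −78 → −40 °C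
Reagents that add atoms: none
Why: Evans asymmetric alkylation in its deconjugative form; γ-deprotonation gives the chelated Z-dienolate 13, which the allylic bromide alkylates at the α-carbon on the face opposite the C4 benzyl group, setting the (2S) centre that becomes the side-chain (R) centre of the target and moving the double bond into the isopropenyl position.

Step 8
Reactants: 14 (4S)-4-benzyl-3-[(2S)-5-methyl-2-(prop-1-en-2-yl)hex-4-enoyl]-1,3-oxazolidin-2-one
Product: 15 (4S)-4-benzyl-3-{(2S)-2-[(3,3-dimethyloxiran-2-yl)methyl]-3-methylbut-3-enoyl}-1,3-oxazolidin-2-one (both oxirane epimers)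
Conditions: mCPBA (1.05 equiv), NaHCO3, CH2Cl2, 0 °C
Reagents that add atoms: meta-chloroperoxybenzoic acid, `O=C(OO)c1cccc(Cl)c1`
Why: Prilezhaev epoxidation; the peracid should choose the electron-rich trisubstituted alkene over the 1,1-disubstituted isopropenyl group, which is also deactivated by the neighbouring acyl-bearing carbon, and the uncontrolled oxirane centre is erased in step 9.

Step 9
Reactants: 15 (4S)-4-benzyl-3-{(2S)-2-[(3,3-dimethyloxiran-2-yl)methyl]-3-methylbut-3-enoyl}-1,3-oxazolidin-2-one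
Product: 16 (2S)-5-methyl-2-(prop-1-en-2-yl)hexane-1,5-diol
Conditions: LiAlH4, THF, 0 → 25 °C; aqueous NaOH work-up
Reagents that add atoms: none
Why: Hydride reduction with LiAlH4 should both cleave the imide reductively to the primary alcohol (releasing the auxiliary) and open the trisubstituted epoxide at its less substituted carbon to the tertiary alcohol, without touching the stereocentre.

Step 10
Reactants: 16 (2S)-5-methyl-2-(prop-1-en-2-yl)hexane-1,5-diol
Product: 17 (5S)-5-(iodomethyl)-2,6-dimethylhept-6-en-2-ol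
Conditions: I2, PPh3, imidazole, CH2Cl2, 0 °C
Reagents that add atoms: iodine, `II`
Why: Appel-type iodination is selective for the primary hydroxyl, because the tertiary one cannot give a displaceable oxyphosphonium at 0 °C.

Step 11
Reactants: 17 (5S)-5-(iodomethyl)-2,6-dimethylhept-6-en-2-ol
Product: 18 triethyl{[(5S)-5-(iodomethyl)-2,6-dimethylhept-6-en-2-yl]oxy}silane
Conditions: TESOTf, 2,6-lutidine, CH2Cl2, −78 → 0 °C
Reagents that add atoms: triethylsilyl trifluoromethanesulfonate, `CC[Si](CC)(CC)OS(=O)(=O)C(F)(F)F`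
Why: Silylation of a hindered tertiary alcohol needs the silyl triflate with 2,6-lutidine, conditions that leave the primary iodide and the alkene untouched.

Step 12
Reactants: 18 triethyl{[(5S)-5-(iodomethyl)-2,6-dimethylhept-6-en-2-yl]oxy}silane, 7 1-[2-({2,4-bis[(TBS)oxy]phenyl}methoxy)-6-[(TBS)oxy]-3-iodo-4-methoxyphenyl]ethan-1-one
Product: 20 1-[2-({2,4-bis[(TBS)oxy]phenyl}methoxy)-6-[(TBS)oxy]-4-methoxy-3-{(2R)-5-methyl-2-(prop-1-en-2-yl)-5-[(TES)oxy]hexyl}phenyl]ethan-1-one, via alkylzinc iodide 19 (not isolated)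
Conditions: Zn dust, LiCl, THF, 40 °C (activation: BrCH2CH2Br, Me3SiCl); then 7, Pd(OAc)2 (3 mol %), SPhos (6 mol %), THF, 25 → 50 °C
Reagents that add atoms: none
Why: Negishi sp3–sp2 cross-coupling; LiCl-assisted zinc insertion into the primary iodide gives 19, which tolerates the ketone and silyl ethers, and the Pd(OAc)2/SPhos system is known to couple primary alkylzinc halides with doubly ortho-substituted, electron-rich aryl iodides faster than β-hydride elimination, the centre β to zinc taking no part.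

Step 13
Reactants: 20 1-[2-({2,4-bis[(TBS)oxy]phenyl}methoxy)-6-[(TBS)oxy]-4-methoxy-3-{(2R)-5-methyl-2-(prop-1-en-2-yl)-5-[(TES)oxy]hexyl}phenyl]ethan-1-one
Product: 23 1-[2-({2,4-bis[(TBS)oxy]phenyl}methoxy)-6-[(TBS)oxy]-4-methoxy-3-{(2R)-5-methyl-2-(prop-1-en-2-yl)-5-[(TES)oxy]hexyl}phenyl]-2-diazoethan-1-one, via lithium enolate 21 (not isolated), via trifluoroacetyl ketone 22 (not isolated)
Conditions: LiN(SiMe3)2, THF, −78 °C; CF3CO2CH2CF3, −78 °C; then MsN3, Et3N, H2O (1 equiv), MeCN, 25 °C
Reagents that add atoms: methanesulfonyl azide, `CS(=O)(=O)N=[N+]=[N-]`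
Why: Detrifluoroacetylative diazo transfer; the kinetic lithium enolate of the methyl ketone is trifluoroacetylated, and the activated diketone 22 takes the diazo group from the sulfonyl azide and loses the trifluoroacetyl group as the sulfonamide, giving the diazomethyl ketone under conditions the silyl ethers should tolerate.

Step 14
Reactants: 23 1-[2-({2,4-bis[(TBS)oxy]phenyl}methoxy)-6-[(TBS)oxy]-4-methoxy-3-{(2R)-5-methyl-2-(prop-1-en-2-yl)-5-[(TES)oxy]hexyl}phenyl]-2-diazoethan-1-one
Product: 24 (2S)-2-{2,4-bis[(TBS)oxy]phenyl}-5-[(TBS)oxy]-7-methoxy-8-{(2R)-5-methyl-2-(prop-1-en-2-yl)-5-[(TES)oxy]hexyl}-2,3-dihydro-4H-chromen-4-one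
Conditions: Rh2(DOSP)4 (2 mol %, the enantiomer that delivers the 2S flavanone), CH2Cl2, 0 → 25 °C, slow addition of 23
Reagents that add atoms: none
Why: The dirhodium carboxylate expels N2 from the diazoketone to give an electrophilic rhodium carbenoid at C3, which inserts into one benzylic C–H of the benzyl ether on the C8a oxygen through a concerted, asynchronous three-centre transition state with hydride-transfer character, creating the C2–C3 bond. The closest known reaction type is the intramolecular C–H insertion of 2-alkoxyphenyl α-diazoketones to 2-substituted chroman-4-ones under chiral dirhodium N-arylsulfonylprolinates. Ring C closes as a six-membered ring by 1,6-insertion, the carbenoid carbon C3 bonding to the ether α-carbon (which becomes C2) while C4, C4a, C8a and O1 are already in place. The new C2 centre is set by catalyst control: the chiral prolinate ligands select one of the two diastereotopic benzylic hydrogens, and the remote side-chain centre exerts no bias but makes any 2R product a diastereomer that can be removed. The step needs insertion to outrun oxonium-ylide formation with [1,2]-benzyl shift, cyclopropanation and attack on ring B; the substrate favours this because the ether oxygen and the ortho and para silyloxy groups of ring B make the benzylic C–H strongly hydridic, the ether oxygen is conjugated to ring A and crowded by two ortho substituents, the C5 oxygen carries a silyl group with no C–H on the atom next to oxygen, and the isopropenyl group cannot reach C3.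

Step 15
Reactants: 24 (2S)-2-{2,4-bis[(TBS)oxy]phenyl}-5-[(TBS)oxy]-7-methoxy-8-{(2R)-5-methyl-2-(prop-1-en-2-yl)-5-[(TES)oxy]hexyl}-2,3-dihydro-4H-chromen-4-one
Product: 25 (2S)-2-(2,4-dihydroxyphenyl)-5-hydroxy-8-[(2R)-5-hydroxy-5-methyl-2-(prop-1-en-2-yl)hexyl]-7-methoxy-2,3-dihydro-4H-chromen-4-one (CNP0106344.1)
Conditions: HF·pyridine, pyridine, THF, 0 → 25 °C
Reagents that add atoms: none
Why: Fluoride-mediated cleavage of the three aryl TBS ethers and the tertiary TES ether under buffered, weakly acidic conditions, chosen because basic fluoride could open the flavanone to the chalcone (retro-oxa-Michael) and erode the C2 centre.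

**Compound list**

1 | 2',6'-dihydroxy-4'-methoxyacetophenone | `COc1cc(O)c(C(C)=O)c(O)c1` | starting material
2 | 1-{2-[(TBS)oxy]-6-hydroxy-4-methoxyphenyl}ethan-1-one | `COc1cc(O)c(C(C)=O)c(O[Si](C)(C)C(C)(C)C)c1` | intermediate
3 | 1-{6-[(TBS)oxy]-2-hydroxy-3-iodo-4-methoxyphenyl}ethan-1-one | `COc1cc(O[Si](C)(C)C(C)(C)C)c(C(C)=O)c(O)c1I` | intermediate
4 | 2,4-dihydroxybenzaldehyde | `O=Cc1ccc(O)cc1O` | starting material
5 | 2,4-bis[(TBS)oxy]benzaldehyde | `O=Cc1ccc(O[Si](C)(C)C(C)(C)C)cc1O[Si](C)(C)C(C)(C)C` | intermediate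
6 | {2,4-bis[(TBS)oxy]phenyl}methanol | `OCc1ccc(O[Si](C)(C)C(C)(C)C)cc1O[Si](C)(C)C(C)(C)C` | intermediate
7 | 1-[2-({2,4-bis[(TBS)oxy]phenyl}methoxy)-6-[(TBS)oxy]-3-iodo-4-methoxyphenyl]ethan-1-one | `COc1cc(O[Si](C)(C)C(C)(C)C)c(C(C)=O)c(OCc2ccc(O[Si](C)(C)C(C)(C)C)cc2O[Si](C)(C)C(C)(C)C)c1I` | intermediate
8 | (4S)-4-benzyl-1,3-oxazolidin-2-one | `O=C1N[C@@H](Cc2ccccc2)CO1` | starting material
9 | 3-methylbut-2-enoyl chloride | `CC(C)=CC(=O)Cl` | starting material
10 | lithium salt of 8, N-lithio-(4S)-4-benzyl-1,3-oxazolidin-2-one (not isolated) | `[Li+].O=C1[N-][C@@H](Cc2ccccc2)CO1` | intermediate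
11 | (4S)-4-benzyl-3-(3-methylbut-2-enoyl)-1,3-oxazolidin-2-one | `CC(C)=CC(=O)N1[C@@H](Cc2ccccc2)COC1=O` | intermediate
12 | prenyl bromide (1-bromo-3-methylbut-2-ene) | `CC(C)=CCBr` | starting material
13 | sodium (Z)-dienolate of 11 (not isolated) | `[Na+].O=C1OC[C@H](Cc2ccccc2)N1/C([O-])=C/C(C)=C` | intermediate
14 | (4S)-4-benzyl-3-[(2S)-5-methyl-2-(prop-1-en-2-yl)hex-4-enoyl]-1,3-oxazolidin-2-one | `C=C(C)[C@H](CC=C(C)C)C(=O)N1[C@@H](Cc2ccccc2)COC1=O` | intermediate
15 | (4S)-4-benzyl-3-{(2S)-2-[(3,3-dimethyloxiran-2-yl)methyl]-3-methylbut-3-enoyl}-1,3-oxazolidin-2-one, both oxirane epimers | `C=C(C)[C@H](CC1OC1(C)C)C(=O)N2[C@@H](Cc3ccccc3)COC2=O` | intermediate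
16 | (2S)-5-methyl-2-(prop-1-en-2-yl)hexane-1,5-diol | `C=C(C)[C@H](CCC(C)(C)O)CO` | intermediate
17 | (5S)-5-(iodomethyl)-2,6-dimethylhept-6-en-2-ol | `C=C(C)[C@H](CCC(C)(C)O)CI` | intermediate
18 | triethyl{[(5S)-5-(iodomethyl)-2,6-dimethylhept-6-en-2-yl]oxy}silane | `C=C(C)[C@H](CCC(C)(C)O[Si](CC)(CC)CC)CI` | intermediate
19 | {(2S)-5-methyl-2-(prop-1-en-2-yl)-5-[(TES)oxy]hexyl}zinc iodide (not isolated) | `C=C(C)[C@H](CCC(C)(C)O[Si](CC)(CC)CC)C[Zn]I` | intermediate
20 | 1-[2-({2,4-bis[(TBS)oxy]phenyl}methoxy)-6-[(TBS)oxy]-4-methoxy-3-{(2R)-5-methyl-2-(prop-1-en-2-yl)-5-[(TES)oxy]hexyl}phenyl]ethan-1-one | `C=C(C)[C@H](CCC(C)(C)O[Si](CC)(CC)CC)Cc1c(OC)cc(O[Si](C)(C)C(C)(C)C)c(C(C)=O)c1OCc1ccc(O[Si](C)(C)C(C)(C)C)cc1O[Si](C)(C)C(C)(C)C` | intermediate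
21 | lithium enolate of 20 (not isolated) | `[Li+].C=C(C)[C@H](CCC(C)(C)O[Si](CC)(CC)CC)Cc1c(OC)cc(O[Si](C)(C)C(C)(C)C)c(C(=C)[O-])c1OCc1ccc(O[Si](C)(C)C(C)(C)C)cc1O[Si](C)(C)C(C)(C)C` | intermediate
22 | trifluoroacetyl ketone of 20, the 1-aryl-4,4,4-trifluorobutane-1,3-dione (not isolated) | `C=C(C)[C@H](CCC(C)(C)O[Si](CC)(CC)CC)Cc1c(OC)cc(O[Si](C)(C)C(C)(C)C)c(C(=O)CC(=O)C(F)(F)F)c1OCc1ccc(O[Si](C)(C)C(C)(C)C)cc1O[Si](C)(C)C(C)(C)C` | intermediate
23 | 1-[2-({2,4-bis[(TBS)oxy]phenyl}methoxy)-6-[(TBS)oxy]-4-methoxy-3-{(2R)-5-methyl-2-(prop-1-en-2-yl)-5-[(TES)oxy]hexyl}phenyl]-2-diazoethan-1-one | `C=C(C)[C@H](CCC(C)(C)O[Si](CC)(CC)CC)Cc1c(OC)cc(O[Si](C)(C)C(C)(C)C)c(C(=O)C=[N+]=[N-])c1OCc1ccc(O[Si](C)(C)C(C)(C)C)cc1O[Si](C)(C)C(C)(C)C` | intermediate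
24 | (2S)-2-{2,4-bis[(TBS)oxy]phenyl}-5-[(TBS)oxy]-7-methoxy-8-{(2R)-5-methyl-2-(prop-1-en-2-yl)-5-[(TES)oxy]hexyl}-2,3-dihydro-4H-chromen-4-one | `C=C(C)[C@H](CCC(C)(C)O[Si](CC)(CC)CC)Cc1c(OC)cc(O[Si](C)(C)C(C)(C)C)c2c1O[C@H](c1ccc(O[Si](C)(C)C(C)(C)C)cc1O[Si](C)(C)C(C)(C)C)CC2=O` | intermediate
25 | (2S)-2-(2,4-dihydroxyphenyl)-5-hydroxy-8-[(2R)-5-hydroxy-5-methyl-2-(prop-1-en-2-yl)hexyl]-7-methoxy-2,3-dihydro-4H-chromen-4-one | `C=C(C)[C@H](CCC(C)(C)O)Cc1c(OC)cc(O)c2c1O[C@H](c1ccc(O)cc1O)CC2=O` | target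

**Step count and risks**

Total step count: 15. Longest linear sequence: 10 steps (steps 6 to 15, from 8 and 9).

Steps most likely to fail:

1. Step 14. The carbenoid may be captured by the lone pair of the ether oxygen (oxonium ylide, then [1,2]-shift of the electron-rich benzyl group), or the two diastereotopic benzylic hydrogens may be poorly distinguished. Fallback: ring C would be closed through O1–C2 by an oxa-Michael addition instead. Setting out from 20, the electron-rich benzyl ether would be cleaved oxidatively (DDQ, CH2Cl2/pH 7 buffer, 0 °C; aldehyde 5 is returned) to the 2'-hydroxyacetophenone F1. Its dianion (LiN(SiMe3)2, 2.2 equiv, THF, −78 °C) would be added to aldehyde 5 to give the β-hydroxy ketone F2. Loss of water (catalytic pyridinium p-toluenesulfonate, toluene, 50 °C) should give the (E)-2'-hydroxychalcone F3. Cyclisation of the chalcone under a quinine- or quinidine-derived bifunctional thiourea (asymmetric intramolecular oxa-Michael addition), using the pseudoenantiomer that gives the 2S product, would come back to the route at 24; any 2R epimer is a diastereomer and would be removed by chromatography.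

2. Step 12. Zinc insertion may stall, or the doubly ortho-flanked arylpalladium intermediate may be reduced or undergo β-hydride elimination before it transmetalates. Fallback: a B-alkyl Suzuki–Miyaura coupling. Setting out from 18, iodine–lithium exchange (t-BuLi, 2.1 equiv, Et2O, −78 °C) and trapping with 9-methoxy-9-borabicyclo[3.3.1]nonane would give the lithium borinate ate complex F4. This would be coupled with 7 under PdCl2(dppf) in THF/DMF at 25–50 °C without added aqueous base (so the aryl silyl ethers are spared), coming back to the route at 20.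

3. Step 13. Under the strong amide base the C6' silyl group may migrate to the enolate oxygen, or it may be lost at the trifluoroacetyl stage with ring closure to a 2-trifluoromethylchromone. Fallback: setting out from 20, the enolate would be trapped as it forms (LiN(SiMe3)2 added to 20 and Me3SiCl, THF, −78 °C) as the trimethylsilyl enol ether F5. NBS (THF, −78 °C) would convert it into the bromomethyl ketone F6. N,N'-Ditosylhydrazine and DBU (THF, 0 °C) would then replace bromide by the diazo group through substitution and double sulfinate elimination, coming back to the route at 23.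

**Further compounds**

F1 | step 14 | 1-{6-[(TBS)oxy]-2-hydroxy-4-methoxy-3-[(2R)-5-methyl-2-(prop-1-en-2-yl)-5-[(TES)oxy]hexyl]phenyl}ethan-1-one | `C=C(C)[C@H](CCC(C)(C)O[Si](CC)(CC)CC)Cc1c(OC)cc(O[Si](C)(C)C(C)(C)C)c(C(C)=O)c1O`
F2 | step 14 | 3-{2,4-bis[(TBS)oxy]phenyl}-3-hydroxy-1-{6-[(TBS)oxy]-2-hydroxy-4-methoxy-3-[(2R)-5-methyl-2-(prop-1-en-2-yl)-5-[(TES)oxy]hexyl]phenyl}propan-1-one, both carbinol epimers | `C=C(C)[C@H](CCC(C)(C)O[Si](CC)(CC)CC)Cc1c(OC)cc(O[Si](C)(C)C(C)(C)C)c(C(=O)CC(O)c2ccc(O[Si](C)(C)C(C)(C)C)cc2O[Si](C)(C)C(C)(C)C)c1O`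
F3 | step 14 | (E)-3-{2,4-bis[(TBS)oxy]phenyl}-1-{6-[(TBS)oxy]-2-hydroxy-4-methoxy-3-[(2R)-5-methyl-2-(prop-1-en-2-yl)-5-[(TES)oxy]hexyl]phenyl}prop-2-en-1-one | `C=C(C)[C@H](CCC(C)(C)O[Si](CC)(CC)CC)Cc1c(OC)cc(O[Si](C)(C)C(C)(C)C)c(C(=O)/C=C/c2ccc(O[Si](C)(C)C(C)(C)C)cc2O[Si](C)(C)C(C)(C)C)c1O`
F4 | step 12 | lithium 9-methoxy-9-{(2S)-5-methyl-2-(prop-1-en-2-yl)-5-[(TES)oxy]hexyl}-9-boratabicyclo[3.3.1]nonane | `[Li+].C=C(C)[C@H](CCC(C)(C)O[Si](CC)(CC)CC)C[B-]1(OC)C2CCCC1CCC2`
F5 | step 13 | trimethylsilyl enol ether of 20 | `C=C(C)[C@H](CCC(C)(C)O[Si](CC)(CC)CC)Cc1c(OC)cc(O[Si](C)(C)C(C)(C)C)c(C(=C)O[Si](C)(C)C)c1OCc1ccc(O[Si](C)(C)C(C)(C)C)cc1O[Si](C)(C)C(C)(C)C`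
F6 | step 13 | bromomethyl ketone of 20, the 2-bromo-1-arylethan-1-one | `C=C(C)[C@H](CCC(C)(C)O[Si](CC)(CC)CC)Cc1c(OC)cc(O[Si](C)(C)C(C)(C)C)c(C(=O)CBr)c1OCc1ccc(O[Si](C)(C)C(C)(C)C)cc1O[Si](C)(C)C(C)(C)C`
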